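**Retrosynthetic overview**

1. Target 16 comes from its 7,4'-bis(triisopropylsilyl) ether 15 by Si–O cleavage.
2. 15 is cut into the pyranone bis(diazo ketone) 9 and two molecules of siloxyalkyne 12 by a twofold diazo ketone/siloxyalkyne benzannulation, which breaks C8–C8a, C7–C8, C5–C6 and C4a–C5 (ring A) and C5'–C6', C4'–C5', C2'–C3' and C1'–C2' (ring B). The structural feature used is that both benzene rings carry OH, prenyl, O and H on four consecutive carbons (C5/C6/C7/C8 and C2'/C3'/C4'/C5'), while ring C (O1, C2, C3, C4, C4a, C8a) is a 4-pyranone whose C4a=C8a bond can serve as the alkene of a vinylketene.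
3. 9 comes from diketone 7 by twofold diazo transfer; 7 from enol triflate 5 and methyl vinyl ketone 6 by Heck coupling; 5 from kojic acid 1 (O5 to OTf, CH2OH to acetyl).
4. 12 comes from ethyl 4-methylpent-3-enoate 10 by one-carbon ynolate homologation and O-silylation.
5. Ring order: ring C is bought with kojic acid; rings A and B are closed together in step 8. The target has no stereocentre.

Key step: step 8

Assumption: in step 6 the crude tetraketone 8 is taken into the diazo transfer after an acidic wash without purification, so the sequence counts as one step.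

**Route**

Step 1
Reactants: 1 kojic acid (5-hydroxy-2-(hydroxymethyl)-4H-pyran-4-one)
Product: 2 6-(hydroxymethyl)-4-oxo-4H-pyran-3-yl trifluoromethanesulfonate
Conditions: PhNTf2 (1.05 equiv), Et3N, DMF, 0 °C → rt
Reagents that add atoms: N-phenylbis(trifluoromethanesulfonimide), O=S(=O)(N(c1ccccc1)S(=O)(=O)C(F)(F)F)C(F)(F)F
Why: Chemoselective triflation of the acidic enolic O5–H, since the mild triflyl donor sulfonylates the enolate-type oxygen formed by Et3N and leaves the neutral primary alcohol alone.

Step 2
Reactants: 2 6-(hydroxymethyl)-4-oxo-4H-pyran-3-yl trifluoromethanesulfonate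
Product: 3 6-formyl-4-oxo-4H-pyran-3-yl trifluoromethanesulfonate
Conditions: Dess–Martin periodinane, CH2Cl2, rt
Reagents that add atoms: none
Why: Dess–Martin oxidation of the activated, allylic-type primary alcohol should stop at the aldehyde under neutral conditions that tolerate the enol triflate and the pyranone.

Step 3
Reactants: 3 6-formyl-4-oxo-4H-pyran-3-yl trifluoromethanesulfonate
Product: 4 6-(1-hydroxyethyl)-4-oxo-4H-pyran-3-yl trifluoromethanesulfonate (racemic)
Conditions: MeTi(OiPr)3, THF, −40 → 0 °C
Reagents that add atoms: methyltitanium triisopropoxide, C[Ti](OC(C)C)(OC(C)C)OC(C)C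
Why: Carbonyl addition of a weakly basic methyltitanium reagent, which is selective for the very electrophilic aldehyde over the vinylogous ester carbonyl and the triflate; the carbinol centre forms as a racemate and is removed in step 4.

Step 4
Reactants: 4 6-(1-hydroxyethyl)-4-oxo-4H-pyran-3-yl trifluoromethanesulfonate
Product: 5 6-acetyl-4-oxo-4H-pyran-3-yl trifluoromethanesulfonate
Conditions: Dess–Martin periodinane, CH2Cl2, rt
Reagents that add atoms: none
Why: Dess–Martin oxidation of the secondary alcohol to the methyl ketone without touching the triflate.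

Step 5
Reactants: 5 6-acetyl-4-oxo-4H-pyran-3-yl trifluoromethanesulfonate; 6 methyl vinyl ketone (but-3-en-2-one)
Product: 7 2-acetyl-5-[(E)-3-oxobut-1-enyl]-4H-pyran-4-one
Conditions: Pd(OAc)2 (5 mol %), PPh3 (10 mol %), Et3N, DMF, 60 °C
Reagents that add atoms: none
Why: Mizoroki–Heck coupling, in which zerovalent palladium inserts into the electron-poor enol triflate, the pyranonyl group adds to the terminal carbon of the enone and syn β-hydride elimination gives the E alkene.

Step 6
Reactants: 7 2-acetyl-5-[(E)-3-oxobut-1-enyl]-4H-pyran-4-one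
Product: 9 2-(diazoacetyl)-5-[(E)-4-diazo-3-oxobut-1-enyl]-4H-pyran-4-one, via bis(trifluoroacetyl) tetraketone 8 (not isolated)
Conditions: LiN(SiMe3)2 (2.2 equiv), THF, −78 °C (inverse addition); CF3CO2CH2CF3; dilute HCl wash; then MsN3, Et3N, H2O, MeCN, rt, dark
Reagents that add atoms: methanesulfonyl azide, CS(=O)(=O)N=[N+]=[N-] (gives the two N2 units of 9); 2,2,2-trifluoroethyl trifluoroacetate, O=C(OCC(F)(F)F)C(F)(F)F (its CF3CO groups stay only in 8)
Why: Danheiser detrifluoroacetylative diazo transfer, in which kinetic enolisation of both methyl ketones and Claisen trifluoroacetylation activate the two methyl carbons so that the sulfonyl azide transfers N2 with loss of the trifluoroacetyl group; this is the standard entry to enone-derived diazo ketones, which acylation of diazomethane serves poorly.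

Step 7
Reactants: 10 ethyl 4-methylpent-3-enoate
Product: 12 triisopropyl(5-methylhex-4-en-1-ynyloxy)silane, via lithium ynolate 11 (not isolated)
Conditions: CH2Br2, lithium 2,2,6,6-tetramethylpiperidide, THF, −78 °C; LiN(SiMe3)2, −78 → −20 °C; n-BuLi, −78 °C → rt; iPr3SiCl, −78 °C → rt
Reagents that add atoms: dibromomethane, BrCBr (gives the alkyne carbon that bears the prenyl group); chlorotriisopropylsilane, CC(C)[Si](Cl)(C(C)C)C(C)C
Why: Kowalski ynolate formation, in which LiCHBr2 adds to the ester, the dibromo ketone enolate undergoes Br/Li exchange and 1,2-shift of the prenyl group to the ynolate, and the bulky silyl chloride silylates on oxygen.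

Step 8
Reactants: 9 2-(diazoacetyl)-5-[(E)-4-diazo-3-oxobut-1-enyl]-4H-pyran-4-one; 12 triisopropyl(5-methylhex-4-en-1-ynyloxy)silane (two molecules incorporated, 3 equiv used)
Product: 15 7,4'-bis-O-(triisopropylsilyl) derivative of the target, via bis(vinylketene) 13 (not isolated), via bis(cyclobutenone) 14 (not isolated)
Conditions: 12 (3 equiv), hν (>300 nm, Pyrex), degassed ClCH2CH2Cl (0.02 M), rt; then 80 °C, dark
Reagents that add atoms: none
Why: Loss of N2 under light and Wolff shift (forming C8–C8a and C5'–C6') turn each diazo ketone into a vinylketene (13), whose alkene is the pyranone C2=C3 bond (future C8a–C4a) on one arm and the E side-chain alkene (future C6'–C1') on the other; the nucleophilic, prenyl-bearing carbon of 12 attacks each ketene carbonyl carbon and [2+2] closure (forming C5–C6, C7–C8, C2'–C3', C4'–C5') gives the 4-alkenyl-3-siloxycyclobutenones 14. On warming, each cyclobutenone opens in a conrotatory four-electron step to a dienylketene, which closes in a disrotatory six-electron electrocyclisation and tautomerises to the phenol. The closest known reaction is the Danheiser benzannulation of alkenyl, aryl and heteroaryl α-diazo ketones with triisopropylsiloxyalkynes to resorcinol monosilyl ethers, here run on two arms of one molecule. Ring A closes by bonding the ketene carbon (C5) to pyranone C3 (C4a) and ring B by bonding the ketene carbon (C2') to the side-chain carbon that carries the pyranone (C1'), both as 6π electrocyclic closures; the only stereocentres formed (cyclobutenone C4 and the sp3 carbon of each cyclohexadienone) are transient and vanish on aromatisation. The step needs a single regiochemistry of ketene–alkyne union, which the polarisation of the siloxyalkyne secures, so that OH, prenyl and OSi fall on three neighbouring carbons with O5 and O2' free and O7 and O4' silylated; it also needs the ketenes to prefer the electron-rich alkyne over the prenyl alkenes and the product phenols (excess 12, dilution) and the side chain to stay E, which irradiation above 300 nm should favour and which keeps the ketene away from pyranone C6.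

Step 9
Reactants: 15 7,4'-bis-O-(triisopropylsilyl) derivative of the target
Product: 16 target
Conditions: nBu4NF (2.2 equiv), AcOH (2.2 equiv), THF, 0 °C
Reagents that add atoms: none
Why: Fluoride-induced cleavage of the two aryl silyl ethers, with acetic acid buffering the phenoxides so that the prenyl groups and the isoflavone ring are not exposed to strong base.

**Compound list**

1 | kojic acid, 5-hydroxy-2-(hydroxymethyl)-4H-pyran-4-one | OCc1cc(=O)c(O)co1 | starting material
2 | 6-(hydroxymethyl)-4-oxo-4H-pyran-3-yl trifluoromethanesulfonate | OCc1cc(=O)c(OS(=O)(=O)C(F)(F)F)co1 | intermediate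
3 | 6-formyl-4-oxo-4H-pyran-3-yl trifluoromethanesulfonate | O=Cc1cc(=O)c(OS(=O)(=O)C(F)(F)F)co1 | intermediate
4 | 6-(1-hydroxyethyl)-4-oxo-4H-pyran-3-yl trifluoromethanesulfonate, racemic | CC(O)c1cc(=O)c(OS(=O)(=O)C(F)(F)F)co1 | intermediate
5 | 6-acetyl-4-oxo-4H-pyran-3-yl trifluoromethanesulfonate | CC(=O)c1cc(=O)c(OS(=O)(=O)C(F)(F)F)co1 | intermediate
6 | methyl vinyl ketone, but-3-en-2-one | CC(=O)C=C | starting material
7 | 2-acetyl-5-[(E)-3-oxobut-1-enyl]-4H-pyran-4-one | CC(=O)/C=C/c1coc(C(C)=O)cc1=O | intermediate
8 | 2-(4,4,4-trifluoro-3-oxobutanoyl)-5-[(E)-6,6,6-trifluoro-3,5-dioxohex-1-enyl]-4H-pyran-4-one (drawn as tetraketone, present enolised; not isolated) | O=C(CC(=O)C(F)(F)F)/C=C/c1coc(C(=O)CC(=O)C(F)(F)F)cc1=O | intermediate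
9 | 2-(diazoacetyl)-5-[(E)-4-diazo-3-oxobut-1-enyl]-4H-pyran-4-one | [N-]=[N+]=CC(=O)/C=C/c1coc(C(=O)C=[N+]=[N-])cc1=O | intermediate
10 | ethyl 4-methylpent-3-enoate | CCOC(=O)CC=C(C)C | starting material
11 | lithium 5-methylhex-4-en-1-yn-1-olate (not isolated) | [Li+].[O-]C#CCC=C(C)C | intermediate
12 | triisopropyl(5-methylhex-4-en-1-ynyloxy)silane | CC(C)=CCC#CO[Si](C(C)C)(C(C)C)C(C)C | intermediate
13 | 2-(2-oxoethenyl)-5-[(1E)-4-oxobuta-1,3-dienyl]-4H-pyran-4-one, the bis(vinylketene) (not isolated) | O=C=C/C=C/c1coc(C=C=O)cc1=O | intermediate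
14 | 2-[3-(3-methylbut-2-enyl)-2-oxo-4-(triisopropylsilyloxy)cyclobut-3-enyl]-5-{(E)-2-[3-(3-methylbut-2-enyl)-2-oxo-4-(triisopropylsilyloxy)cyclobut-3-enyl]ethenyl}-4H-pyran-4-one, mixture of diastereomers (not isolated) | CC(C)=CCC1=C(O[Si](C(C)C)(C(C)C)C(C)C)C(/C=C/c2coc(C3C(=O)C(CC=C(C)C)=C3O[Si](C(C)C)(C(C)C)C(C)C)cc2=O)C1=O | intermediate
15 | 5-hydroxy-3-[2-hydroxy-3-(3-methylbut-2-enyl)-4-(triisopropylsilyloxy)phenyl]-6-(3-methylbut-2-enyl)-7-(triisopropylsilyloxy)-4H-chromen-4-one | CC(C)=CCc1c(O[Si](C(C)C)(C(C)C)C(C)C)ccc(-c2coc3cc(O[Si](C(C)C)(C(C)C)C(C)C)c(CC=C(C)C)c(O)c3c2=O)c1O | intermediate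
16 | 3-[2,4-dihydroxy-3-(3-methylbut-2-enyl)phenyl]-5,7-dihydroxy-6-(3-methylbut-2-enyl)-4H-chromen-4-one | CC(C)=CCc1c(O)ccc(-c2coc3cc(O)c(CC=C(C)C)c(O)c3c2=O)c1O | target

**Step count**

Total: 9 steps. Longest linear sequence: 8 steps (steps 1–6, 8 and 9, from kojic acid); step 7 is a one-step side branch.

**Steps most likely to fail**

Step 8 (key step). Several processes may divert it:
- light-driven E→Z isomerisation of the side-chain alkene, after which the ketene of that arm could close directly onto pyranone C6 without taking up the alkyne;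
- photorearrangement of the 4-pyranone;
- acylation of phenolic hydroxyls already formed by ketenes still being generated on the other arm;
- unequal rates of the two arms, leaving half-annulated mixtures.

Fallback: the two annulations are run one after the other, so that each ketene is generated in a molecule without a second diazo group and each cascade can be optimised alone. Setting out from 5, a single diazo transfer of the step 6 type should give 6-(diazoacetyl)-4-oxo-4H-pyran-3-yl trifluoromethanesulfonate F1. Irradiation and warming with 12 should close ring A first and give 5-hydroxy-6-(3-methylbut-2-enyl)-4-oxo-7-(triisopropylsilyloxy)-4H-chromen-3-yl trifluoromethanesulfonate F2. Heck coupling of F2 with 6 (Pd(OAc)2, PPh3, Et3N, DMF) should give (E)-4-[5-hydroxy-6-(3-methylbut-2-enyl)-4-oxo-7-(triisopropylsilyloxy)-4H-chromen-3-yl]but-3-en-2-one F3. Diazo transfer, with one more equivalent of LiN(SiMe3)2 for the chelated C5 hydroxyl, should give 3-[(E)-4-diazo-3-oxobut-1-enyl]-5-hydroxy-6-(3-methylbut-2-enyl)-7-(triisopropylsilyloxy)-4H-chromen-4-one F4. A second annulation of F4 with 12 closes ring B and comes back to the route at 15.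

Step 6 (twofold diazo transfer). The bis-enolate may condense with itself by Michael or aldol addition, the amide base may add to pyranone C6 and open the ring, or only one arm may be acylated.

Fallback: the diazo ketones are made by acylating a diazomethane equivalent, with no enolate chemistry. Setting out from 2, Heck coupling with acrylic acid (Pd(OAc)2, PPh3, Et3N, DMF) should give (E)-3-[6-(hydroxymethyl)-4-oxo-4H-pyran-3-yl]prop-2-enoic acid F5. Oxidation of the primary alcohol with CrO3/H2SO4 in acetone should give 5-[(E)-2-carboxyethenyl]-4-oxo-4H-pyran-2-carboxylic acid F6. (COCl)2 with catalytic DMF should give (E)-3-[6-(chlorocarbonyl)-4-oxo-4H-pyran-3-yl]prop-2-enoyl chloride F7. Slow addition of F7 to excess Me3SiCHN2 and Et3N in THF–MeCN at 0 °C, with loss of the C-silyl group on work-up, comes back to the route at 9. The low temperature and inverse addition are meant to hold back dipolar cycloaddition at the acryloyl arm.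

Step 7 (siloxyalkyne). The carbenoid or the amide bases may deprotonate the doubly activated α-CH2 of the β,γ-unsaturated ester instead of adding to it, the double bond may move into conjugation, and the ynolate may be silylated on carbon.

Fallback: the ynolate is reached by oxidising an acetylide, so the ester never meets the carbenoid. Setting out from 10, reduction with iBu2AlH (CH2Cl2, −78 °C) should give 4-methylpent-3-enal F8. CBr4/PPh3 (CH2Cl2, 0 °C) should give 1,1-dibromo-5-methylhexa-1,4-diene F9. n-BuLi (2 equiv, THF, −78 °C) should give lithium 5-methylhex-4-en-1-yn-1-ide F10. Oxidation of F10 in the same flask with LiOOtBu (−78 → 0 °C) gives ynolate 11, and O-silylation with iPr3SiOSO2CF3 comes back to the route at 12.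

Further compounds
F1 | step 8 | 6-(diazoacetyl)-4-oxo-4H-pyran-3-yl trifluoromethanesulfonate | [N-]=[N+]=CC(=O)c1cc(=O)c(OS(=O)(=O)C(F)(F)F)co1
F2 | step 8 | 5-hydroxy-6-(3-methylbut-2-enyl)-4-oxo-7-(triisopropylsilyloxy)-4H-chromen-3-yl trifluoromethanesulfonate | CC(C)=CCc1c(O[Si](C(C)C)(C(C)C)C(C)C)cc2occ(OS(=O)(=O)C(F)(F)F)c(=O)c2c1O
F3 | step 8 | (E)-4-[5-hydroxy-6-(3-methylbut-2-enyl)-4-oxo-7-(triisopropylsilyloxy)-4H-chromen-3-yl]but-3-en-2-one | CC(=O)/C=C/c1coc2cc(O[Si](C(C)C)(C(C)C)C(C)C)c(CC=C(C)C)c(O)c2c1=O
F4 | step 8 | 3-[(E)-4-diazo-3-oxobut-1-enyl]-5-hydroxy-6-(3-methylbut-2-enyl)-7-(triisopropylsilyloxy)-4H-chromen-4-one | [N-]=[N+]=CC(=O)/C=C/c1coc2cc(O[Si](C(C)C)(C(C)C)C(C)C)c(CC=C(C)C)c(O)c2c1=O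
F5 | step 6 | (E)-3-[6-(hydroxymethyl)-4-oxo-4H-pyran-3-yl]prop-2-enoic acid | OCc1cc(=O)c(/C=C/C(=O)O)co1
F6 | step 6 | 5-[(E)-2-carboxyethenyl]-4-oxo-4H-pyran-2-carboxylic acid | OC(=O)/C=C/c1coc(C(=O)O)cc1=O
F7 | step 6 | (E)-3-[6-(chlorocarbonyl)-4-oxo-4H-pyran-3-yl]prop-2-enoyl chloride | O=C(Cl)/C=C/c1coc(C(Cl)=O)cc1=O
F8 | step 7 | 4-methylpent-3-enal | CC(C)=CCC=O
F9 | step 7 | 1,1-dibromo-5-methylhexa-1,4-diene | CC(C)=CCC=C(Br)Br
F10 | step 7 | lithium 5-methylhex-4-en-1-yn-1-ide | [Li+].[C-]#CCC=C(C)C
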